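The isoflavone is disconnected at the C4–C4a bond of ring C, which leaves an aryl enol ether carrying ring B and a carboxyl group on one alkene carbon. A single intramolecular Friedel–Crafts acylation closes the pyranone and delivers the complete protected skeleton. The step exploits ring A, an electron-rich phloroglucinol triether in which C8 already bears the 2-methylbut-3-en-2-yl group, so that C4a is the one open carbon next to O1 and the O1 tether can steer the acyl carbon nowhere else. The precursor is the (Z)-3-aryloxy-2-arylacrylic acid 10, joined from a Claisen-derived phenol and the Z enol tosylate of a formylated ring B arylacetate, with all four hydroxyls as benzyl ethers.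

Key step: step 8

Remark: vinylic substitution on the Z tosylate 8 is assumed to proceed with retention; any E isomer of 9 or 10 would be carried on, because the acylium ion of step 8 can rotate about C2–C3.

Step 1
Reactants: 1 3,5-bis(benzyloxy)phenol; 2 prenyl bromide (1-bromo-3-methylbut-2-ene)
Product: 3 1,3-bis(benzyloxy)-5-[(3-methylbut-2-en-1-yl)oxy]benzene
Conditions: K2CO3, acetone, 56 °C
Reagents that add atoms: none
Why: Williamson ether synthesis, in which the phenoxide of 1 displaces bromide from the primary allylic carbon of 2 and the weak base in acetone should favour O- over C-alkylation.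

Step 2
Reactants: 3 1,3-bis(benzyloxy)-5-[(3-methylbut-2-en-1-yl)oxy]benzene
Product: 4 3,5-bis(benzyloxy)-2-(2-methylbut-3-en-2-yl)phenol
Conditions: PhNEt2, 185 °C, argon
Reagents that add atoms: none
Why: Aromatic Claisen rearrangement, whose [3,3]-sigmatropic shift delivers the allyl unit with inversion to one of the two equivalent ortho carbons so that the tertiary carbon ends up on the ring, while the amine solvent should speed enolisation of the dienone ahead of a Cope shift to C4.

Step 3
Reactants: 5 2,4-dihydroxyphenylacetic acid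
Product: 6 benzyl 2-[2,4-bis(benzyloxy)phenyl]acetate
Conditions: BnBr, K2CO3, DMF, 60 °C
Reagents that add atoms: benzyl bromide, BrCc1ccccc1
Why: Threefold Williamson-type alkylation, which should benzylate both phenoxides and the carboxylate in one operation and leaves an ester that activates the methylene group for the next step.

Step 4
Reactants: 6 benzyl 2-[2,4-bis(benzyloxy)phenyl]acetate
Product: 7 benzyl (Z)-2-[2,4-bis(benzyloxy)phenyl]-3-hydroxyprop-2-enoate (hydrogen-bonded enol of the α-formyl ester)
Conditions: NaH, HCO2Bn, THF, 0 °C to rt; 1 M HCl work-up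
Reagents that add atoms: benzyl formate, O=COCc1ccccc1
Why: Crossed Claisen condensation of the arylacetate enolate with a non-enolisable formate, driven by deprotonation of the product, with the formate taken as its benzyl ester so that the only alkoxide in the flask matches the ester and transesterification is excluded.

Step 5
Reactants: 7 benzyl (Z)-2-[2,4-bis(benzyloxy)phenyl]-3-hydroxyprop-2-enoate
Product: 8 benzyl (Z)-2-[2,4-bis(benzyloxy)phenyl]-3-[(4-methylbenzenesulfonyl)oxy]prop-2-enoate (tosyloxy cis to the ester)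
Conditions: TsCl, N-methylimidazole, LiOH, THF, 0 °C
Reagents that add atoms: p-toluenesulfonyl chloride, Cc1ccc(cc1)S(=O)(=O)Cl
Why: O-Sulfonylation of the enolate by the N-tosylimidazolium salt formed from TsCl and N-methylimidazole, in which lithium chelation between the enolate oxygen and the ester carbonyl should fix the Z geometry.

Step 6
Reactants: 4 3,5-bis(benzyloxy)-2-(2-methylbut-3-en-2-yl)phenol; 8 benzyl (Z)-2-[2,4-bis(benzyloxy)phenyl]-3-[(4-methylbenzenesulfonyl)oxy]prop-2-enoate
Product: 9 benzyl (Z)-3-[3,5-bis(benzyloxy)-2-(2-methylbut-3-en-2-yl)phenoxy]-2-[2,4-bis(benzyloxy)phenyl]prop-2-enoate (aryloxy cis to the ester)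
Conditions: Cs2CO3, MeCN, rt
Reagents that add atoms: none
Why: Nucleophilic vinylic substitution by addition–elimination, in which the cesium phenoxide of 4 adds to the unhindered β-carbon of the vinylogous sulfonic–carboxylic anhydride 8 and tosylate leaves from the short-lived ester enolate, which should preserve the Z geometry.

Step 7
Reactants: 9 benzyl (Z)-3-[3,5-bis(benzyloxy)-2-(2-methylbut-3-en-2-yl)phenoxy]-2-[2,4-bis(benzyloxy)phenyl]prop-2-enoate
Product: 10 (Z)-3-[3,5-bis(benzyloxy)-2-(2-methylbut-3-en-2-yl)phenoxy]-2-[2,4-bis(benzyloxy)phenyl]prop-2-enoic acid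
Conditions: LiOH·H2O, THF/H2O, 40 °C; 1 M HCl to pH 3
Reagents that add atoms: lithium hydroxide (hydroxide oxygen), [Li+].[OH-]
Why: Saponification of the benzyl ester by acyl–oxygen cleavage in alcohol-free aqueous THF, which avoids exchange of the aryloxy group by alkoxide and should leave the benzyl ethers, the enol ether and the terminal alkene untouched.

Step 8
Reactants: 10 (Z)-3-[3,5-bis(benzyloxy)-2-(2-methylbut-3-en-2-yl)phenoxy]-2-[2,4-bis(benzyloxy)phenyl]prop-2-enoic acid
Product: 12 5,7-bis(benzyloxy)-3-[2,4-bis(benzyloxy)phenyl]-8-(2-methylbut-3-en-2-yl)chromen-4-one, via mixed trifluoroacetic anhydride 11 (not isolated)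
Conditions: TFAA, CH2Cl2 (high dilution), 0 °C to rt
Reagents that add atoms: none
Why: TFAA converts 10 into the mixed anhydride 11, which should ionise to an acylium ion stabilised by the enol ether oxygen (ketene–oxocarbenium resonance), and this lowers the barrier to rotation about C2–C3 so that any E isomer can reach the reactive Z form. The acyl carbon is then attacked by C4a of ring A and loss of a proton gives the chromenone, an intramolecular Friedel–Crafts acylation whose closest known relatives are the cyclisation of 3-aryloxyacrylic acids to chromones and the TFAA-mediated closure of 2-aryloxybenzoic acids to xanthones. Ring C closes in a 6-exo-trig mode at the acyl carbon, the arene carbon adding to a C=O bond that lies outside the new ring, and this forms the C4–C4a bond. No stereocentre is created. The step needs regioselectivity for C4a, which the O1 tether secures because C8 is blocked by the 2-methylbut-3-en-2-yl group and C6 cannot be reached through a six-membered ring. It also needs chemoselectivity over O-acylation at the 2'-benzyloxy oxygen and over reaction at the terminal alkene, which the absence of a Lewis acid and of a nucleophilic counter-ion, high dilution and low temperature should provide.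

Step 9
Reactants: 12 5,7-bis(benzyloxy)-3-[2,4-bis(benzyloxy)phenyl]-8-(2-methylbut-3-en-2-yl)chromen-4-one
Product: 14 5,7-dihydroxy-3-(2,4-dihydroxyphenyl)-8-(2-methylbut-3-en-2-yl)chromen-4-one, via tetrakis(dichloroboryl) ether 13 (not isolated)
Conditions: BCl3, C6HMe5, CH2Cl2, −78 °C; MeOH quench at −78 °C
Reagents that add atoms: none
Why: Lewis-acid debenzylation with a non-basic cation scavenger, in which BCl3 coordinates each ether oxygen, the benzyl cation is captured by pentamethylbenzene (Friedel–Crafts benzylation) and the aryloxyboron chlorides 13 are methanolysed on quench, all at a temperature where the terminal alkene and the tert-alkyl–aryl bond should not be protonated.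

Compound list
1 | 3,5-bis(benzyloxy)phenol | Oc1cc(OCc2ccccc2)cc(OCc2ccccc2)c1 | starting material
2 | prenyl bromide (1-bromo-3-methylbut-2-ene) | CC(C)=CCBr | starting material
3 | 1,3-bis(benzyloxy)-5-[(3-methylbut-2-en-1-yl)oxy]benzene | CC(C)=CCOc1cc(OCc2ccccc2)cc(OCc2ccccc2)c1 | intermediate
4 | 3,5-bis(benzyloxy)-2-(2-methylbut-3-en-2-yl)phenol | C=CC(C)(C)c1c(O)cc(OCc2ccccc2)cc1OCc1ccccc1 | intermediate
5 | 2,4-dihydroxyphenylacetic acid | O=C(O)Cc1ccc(O)cc1O | starting material
6 | benzyl 2-[2,4-bis(benzyloxy)phenyl]acetate | O=C(Cc1ccc(OCc2ccccc2)cc1OCc1ccccc1)OCc1ccccc1 | intermediate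
7 | benzyl (Z)-2-[2,4-bis(benzyloxy)phenyl]-3-hydroxyprop-2-enoate | O/C=C(\C(=O)OCc1ccccc1)c1ccc(OCc2ccccc2)cc1OCc1ccccc1 | intermediate
8 | benzyl (Z)-2-[2,4-bis(benzyloxy)phenyl]-3-[(4-methylbenzenesulfonyl)oxy]prop-2-enoate | Cc1ccc(cc1)S(=O)(=O)O/C=C(\C(=O)OCc1ccccc1)c1ccc(OCc2ccccc2)cc1OCc1ccccc1 | intermediate
9 | benzyl (Z)-3-[3,5-bis(benzyloxy)-2-(2-methylbut-3-en-2-yl)phenoxy]-2-[2,4-bis(benzyloxy)phenyl]prop-2-enoate | C=CC(C)(C)c1c(OCc2ccccc2)cc(OCc2ccccc2)cc1O/C=C(\C(=O)OCc1ccccc1)c1ccc(OCc2ccccc2)cc1OCc1ccccc1 | intermediate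
10 | (Z)-3-[3,5-bis(benzyloxy)-2-(2-methylbut-3-en-2-yl)phenoxy]-2-[2,4-bis(benzyloxy)phenyl]prop-2-enoic acid | C=CC(C)(C)c1c(OCc2ccccc2)cc(OCc2ccccc2)cc1O/C=C(\C(=O)O)c1ccc(OCc2ccccc2)cc1OCc1ccccc1 | intermediate
11 | (Z)-3-[3,5-bis(benzyloxy)-2-(2-methylbut-3-en-2-yl)phenoxy]-2-[2,4-bis(benzyloxy)phenyl]prop-2-enoic trifluoroacetic anhydride | C=CC(C)(C)c1c(OCc2ccccc2)cc(OCc2ccccc2)cc1O/C=C(\C(=O)OC(=O)C(F)(F)F)c1ccc(OCc2ccccc2)cc1OCc1ccccc1 | intermediate
12 | 5,7-bis(benzyloxy)-3-[2,4-bis(benzyloxy)phenyl]-8-(2-methylbut-3-en-2-yl)chromen-4-one | C=CC(C)(C)c1c(OCc2ccccc2)cc(OCc2ccccc2)c2c(=O)c(-c3ccc(OCc4ccccc4)cc3OCc3ccccc3)coc12 | intermediate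
13 | 5,7-bis[(dichloroboranyl)oxy]-3-{2,4-bis[(dichloroboranyl)oxy]phenyl}-8-(2-methylbut-3-en-2-yl)chromen-4-one | C=CC(C)(C)c1c(OB(Cl)Cl)cc(OB(Cl)Cl)c2c(=O)c(-c3ccc(OB(Cl)Cl)cc3OB(Cl)Cl)coc12 | intermediate
14 | 5,7-dihydroxy-3-(2,4-dihydroxyphenyl)-8-(2-methylbut-3-en-2-yl)chromen-4-one | C=CC(C)(C)c1c(O)cc(O)c2c(=O)c(-c3ccc(O)cc3O)coc12 | target

Total steps: 9. Longest linear sequence: 7 steps (steps 3 to 9, from 5); the ring A branch (steps 1 and 2) joins at step 6.

Steps most likely to fail

Step 8. The mixed anhydride may be diverted by O-acylation at the 2'-benzyloxy oxygen with loss of that benzyl group (lactonisation to a benzofuranone), or it may ionise so slowly that trifluoroacetic acid erodes the enol ether before ring closure. The fallback builds ring C first and attaches ring B last; it sets out from phenol 4 and returns to the route at 12.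
- Magnesium-mediated ortho-formylation of 4 (MgCl2, Et3N, paraformaldehyde, MeCN, reflux) can only reach the single free carbon ortho to the hydroxyl and should give 4,6-bis(benzyloxy)-2-hydroxy-3-(2-methylbut-3-en-2-yl)benzaldehyde F1.
- Addition of MeMgBr (THF, 0 °C) should give racemic 1-[4,6-bis(benzyloxy)-2-hydroxy-3-(2-methylbut-3-en-2-yl)phenyl]ethan-1-ol F2.
- Benzylic oxidation with MnO2 (CH2Cl2, rt) should give 1-[4,6-bis(benzyloxy)-2-hydroxy-3-(2-methylbut-3-en-2-yl)phenyl]ethan-1-one F3.
- Condensation with N,N-dimethylformamide dimethyl acetal (toluene, 90 °C) should give the enaminone (E)-1-[4,6-bis(benzyloxy)-2-hydroxy-3-(2-methylbut-3-en-2-yl)phenyl]-3-(dimethylamino)prop-2-en-1-one F4.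
- Iodine (CHCl3, pyridine, rt) should cyclise the enaminone with loss of dimethylamine to 5,7-bis(benzyloxy)-3-iodo-8-(2-methylbut-3-en-2-yl)chromen-4-one F5.
- Suzuki–Miyaura coupling of this iodide with 2,4-bis(benzyloxy)phenylboronic acid (Pd(PPh3)4, Na2CO3, DME/H2O, 80 °C) would then give 12.

Step 9. Ionising debenzylation may be accompanied by acid-triggered events at the 2-methylbut-3-en-2-yl group: protonation of the terminal alkene, ring closure of the C7 oxygen onto it, or loss of the tert-alkyl group from C8. The fallback sets out from 12 and returns at 14, and it makes no new compound (F0). The four benzyl groups would be removed by SN2 attack of a thiolate (NaSEt, DMF, 80–100 °C, argon), an acid-free dealkylation of aryl alkyl ethers in which they leave as benzyl ethyl sulfide. The phenoxides formed should deactivate ring C toward conjugate addition, and any ring C opened by thiolate attack at C2 should reclose on acidification.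

Step 2. At the temperature of the rearrangement the product phenol may react further, by abnormal Claisen rearrangement or by ring closure of its hydroxyl onto the new alkene, and part of the dienone may escape by Cope shift to C4. The fallback sets out from 3 and returns at 4. The rearrangement would be run with an acylating trap (Ac2O, NaOAc, PhNEt2, 180 °C), so that the phenol is captured as it forms as 3,5-bis(benzyloxy)-2-(2-methylbut-3-en-2-yl)phenyl acetate F6. Mild methanolysis (K2CO3, MeOH, rt) would then release 4.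

Further compounds
F1 | step 8 | 4,6-bis(benzyloxy)-2-hydroxy-3-(2-methylbut-3-en-2-yl)benzaldehyde | O=Cc1c(O)c(C(C)(C)C=C)c(OCc2ccccc2)cc1OCc1ccccc1
F2 | step 8 | 1-[4,6-bis(benzyloxy)-2-hydroxy-3-(2-methylbut-3-en-2-yl)phenyl]ethan-1-ol (racemic) | CC(O)c1c(O)c(C(C)(C)C=C)c(OCc2ccccc2)cc1OCc1ccccc1
F3 | step 8 | 1-[4,6-bis(benzyloxy)-2-hydroxy-3-(2-methylbut-3-en-2-yl)phenyl]ethan-1-one | CC(=O)c1c(O)c(C(C)(C)C=C)c(OCc2ccccc2)cc1OCc1ccccc1
F4 | step 8 | (E)-1-[4,6-bis(benzyloxy)-2-hydroxy-3-(2-methylbut-3-en-2-yl)phenyl]-3-(dimethylamino)prop-2-en-1-one | CN(C)/C=C/C(=O)c1c(O)c(C(C)(C)C=C)c(OCc2ccccc2)cc1OCc1ccccc1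
F5 | step 8 | 5,7-bis(benzyloxy)-3-iodo-8-(2-methylbut-3-en-2-yl)chromen-4-one | C=CC(C)(C)c1c(OCc2ccccc2)cc(OCc2ccccc2)c2c(=O)c(I)coc12
F0 | step 9 | none | none
F6 | step 2 | 3,5-bis(benzyloxy)-2-(2-methylbut-3-en-2-yl)phenyl acetate | CC(=O)Oc1cc(OCc2ccccc2)cc(OCc2ccccc2)c1C(C)(C)C=C
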